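The route rests on cutting the O1–C8a aryl ether bond of the flavanone C ring. Ring A carries bromine at C8a, and a copper-catalysed intramolecular O-arylation lets the C2 carbinol oxygen close the pyran ring in one operation, with C2 and C3 retained. The substrate is an open-chain 1-(bromoaryl)-2,3-diarylpropane-1,3-diol with C2 and C3 already as in the target: C3 comes from a reagent-controlled syn aldol, C2 from a hydroxyl-directed anti reduction. C4 stays a free carbinol of defined configuration; it cannot reach C8a, so the more hindered hydroxyl need not be silylated selectively. The benzoate on the C3 aryl group later becomes the 5-hydroxy-7-methoxyflavone.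

Key step: step 7

Remark: (−)-Ipc2BOTf (from (+)-α-pinene) is assumed to steer the Z-enol borinate of 8 to the aldehyde face that gives (1S,2S)-10; if this benzyl ketone reacts with the opposite sense, (+)-Ipc2BOTf is used and nothing else changes.

Step 1
Reactants: 1 5-bromobenzene-1,3-diol (5-bromoresorcinol)
Product: 2 1,3-bis(benzyloxy)-5-bromobenzene
Conditions: BnBr (2.2 equiv), K2CO3, DMF, 60 °C
Reagents that add atoms: benzyl bromide, BrCc1ccccc1
Why: Williamson ether synthesis, in which both phenoxides are alkylated by the benzylic halide and no other nucleophilic site is present.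

Step 2
Reactants: 2 1,3-bis(benzyloxy)-5-bromobenzene
Product: 4 2,4-bis(benzyloxy)-6-bromobenzaldehyde, via iminium chloride 3 (not isolated)
Conditions: POCl3 (1.5 equiv), DMF, 0 → 70 °C; then aq NaOAc, rt
Reagents that add atoms: N,N-dimethylformamide, CN(C)C=O; water, O
Why: Vilsmeier–Haack formylation, in which the chloroiminium ion should enter para to one benzyloxy group and ortho to the other, next to bromine, and not at the crowded position between the two ethers, which fixes the ring A pattern (C4a between C5–O and C8a–Br).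

Step 3
Reactants: 5 methyl 3-bromo-4-hydroxybenzoate
Product: 6 methyl 4-(benzyloxy)-3-bromobenzoate
Conditions: BnBr (1.1 equiv), K2CO3, acetone, reflux
Reagents that add atoms: benzyl bromide, BrCc1ccccc1
Why: Williamson ether synthesis on an acidic para-acyl phenol, with the methyl ester inert to carbonate in acetone.

Step 4
Reactants: 6 methyl 4-(benzyloxy)-3-bromobenzoate; 7 1-[4-(benzyloxy)phenyl]ethan-1-one
Product: 8 methyl 4-(benzyloxy)-3-{2-[4-(benzyloxy)phenyl]-2-oxoethyl}benzoate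
Conditions: Pd2(dba)3 (1.5 mol%), Xantphos (3.6 mol%), K3PO4 (2.3 equiv), 7 (1.3 equiv), toluene, 80 °C
Reagents that add atoms: none
Why: Buchwald–Hartwig α-arylation of an aryl methyl ketone, where the weak phosphate base spares the ester and the ortho-substituted bromide should stop the reaction at monoarylation.

Step 5
Reactants: 8 methyl 4-(benzyloxy)-3-{2-[4-(benzyloxy)phenyl]-2-oxoethyl}benzoate; 4 2,4-bis(benzyloxy)-6-bromobenzaldehyde
Product: 10 methyl 4-(benzyloxy)-3-{(1S,2S)-1-[2,4-bis(benzyloxy)-6-bromophenyl]-3-[4-(benzyloxy)phenyl]-1-hydroxy-3-oxopropan-2-yl}benzoate, via Z-enol diisopinocampheylborinate 9 (not isolated)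
Conditions: (−)-Ipc2BOTf (1.3 equiv), i-Pr2NEt, CH2Cl2, −78 °C; 4 (1.3 equiv), −78 → −20 °C; then H2O2, pH 7 buffer, MeOH, 0 °C
Reagents that add atoms: none
Why: Paterson aldol reaction, in which the aryl ketone gives the Z-enol borinate and this adds through a Zimmerman–Traxler chair to give the syn aldol, while the isopinocampheyl ligands select the aldehyde face and so set C3 (as in the target) and the relay centre C4.

Step 6
Reactants: 10 the syn aldol of step 5
Product: 11 methyl 4-(benzyloxy)-3-{(1S,2R,3S)-1-[2,4-bis(benzyloxy)-6-bromophenyl]-3-[4-(benzyloxy)phenyl]-1,3-dihydroxypropan-2-yl}benzoate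
Conditions: Me4NBH(OAc)3 (5 equiv), MeCN/AcOH 1:1, −30 °C; aq Rochelle salt; recrystallise to raise enantiomeric purity if required
Reagents that add atoms: none
Why: Evans–Saksena reduction, in which the C4 hydroxyl exchanges onto boron and delivers hydride to the ketone within a chair, giving the 1,3-anti diol and thereby the C2 carbinol (S) anti to the C3 aryl group.

Step 7
Reactants: 11 the bromoaryl anti-1,3-diol of step 6
Product: 12 methyl 4-(benzyloxy)-3-{(2S,3S,4S)-5,7-bis(benzyloxy)-2-[4-(benzyloxy)phenyl]-4-hydroxy-3,4-dihydro-2H-1-benzopyran-3-yl}benzoate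
Conditions: CuI (10 mol%), 3,4,7,8-tetramethyl-1,10-phenanthroline (20 mol%), Cs2CO3 (2 equiv), toluene, 110 °C, argon
Reagents that add atoms: none
Why: Ullmann-type C–O coupling: the C2 alkoxide binds the phenanthroline-ligated Cu(I), the C8a–Br bond adds oxidatively to give an aryl–copper alkoxide held in a seven-membered chelate, and C–O reductive elimination forms O1–C8a. The closest known reaction is the copper-catalysed intramolecular etherification of secondary 3-(2-bromoaryl)propanols to chromans, for which a palladium version is also established. The dihydropyran ring closes by attack of the tethered oxygen on the arene carbon, a 6-exo closure in which O1, C2, C3, C4, C4a and C8a are already contiguous in the chain. No stereocentre is created and none should be lost, since the C2–O, C3–H and C4–O bonds stay intact and, with C4 at the carbinol level, base has no β-hydroxy ketone to cleave or dehydrate. The step needs site selectivity between two secondary benzylic hydroxyls, and the tether supplies it, because the C4 oxygen could only form a four-membered benzoxete. Copper is preferred to palladium because its alkoxides are not prone to β-hydride elimination, and the 2,3-trans-3,4-trans product places all three substituents equatorial.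

Step 8
Reactants: 13 1-(2,6-dihydroxy-4-methoxyphenyl)ethan-1-one
Product: 14 1-[2-(benzyloxy)-6-hydroxy-4-methoxyphenyl]ethan-1-one
Conditions: BnBr (1.0 equiv), K2CO3 (1.1 equiv), acetone, reflux
Reagents that add atoms: benzyl bromide, BrCc1ccccc1
Why: Williamson ether synthesis that should stop at the monoether, because the remaining hydroxyl is chelated to the ketone and much less nucleophilic.

Step 9
Reactants: 12 the flavan-4-ol ester of step 7; 14 1-[2-(benzyloxy)-6-hydroxy-4-methoxyphenyl]ethan-1-one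
Product: 15 1-[2-(benzyloxy)-6-hydroxy-4-methoxyphenyl]-3-(4-(benzyloxy)-3-{(2S,3S,4S)-5,7-bis(benzyloxy)-2-[4-(benzyloxy)phenyl]-4-hydroxy-3,4-dihydro-2H-1-benzopyran-3-yl}phenyl)propane-1,3-dione
Conditions: 14 (3 equiv), LiHMDS (7.5 equiv), THF, −78 °C; 12, −78 °C → rt; AcOH quench
Reagents that add atoms: none
Why: Crossed Claisen condensation (the C–C bond-forming half of the Baker–Venkataraman route), in which the dianion of the o-hydroxyacetophenone acylates on carbon with the methyl ester and the product is trapped as its enolate, while C4 rides as a lithium alkoxide that cannot ring-open as a flavanone enolate would.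

Step 10
Reactants: 15 the 1,3-diketone of step 9
Product: 16 1-[2-(benzyloxy)-6-hydroxy-4-methoxyphenyl]-3-(4-(benzyloxy)-3-{(2S,3R)-5,7-bis(benzyloxy)-2-[4-(benzyloxy)phenyl]-4-oxo-3,4-dihydro-2H-1-benzopyran-3-yl}phenyl)propane-1,3-dione
Conditions: Dess–Martin periodinane (1.5 equiv), NaHCO3, CH2Cl2, 0 °C → rt
Reagents that add atoms: none
Why: Dess–Martin oxidation of the only secondary alcohol under buffered, non-basic conditions, with the diketone expected to sit largely as its cyclic hemiketal or chelated enol and the C2 and C3 centres left untouched.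

Step 11
Reactants: 16 the flavanone diketone of step 10
Product: 17 (2S,3R)-5,7-bis(benzyloxy)-2-[4-(benzyloxy)phenyl]-3-{2-(benzyloxy)-5-[5-(benzyloxy)-7-methoxy-4-oxo-4H-1-benzopyran-2-yl]phenyl}-2,3-dihydro-4H-1-benzopyran-4-one
Conditions: p-TsOH·H2O (10 mol%), toluene, 60 °C
Reagents that add atoms: none
Why: Acid-catalysed cyclodehydration of the o-hydroxyaryl 1,3-diketone through its 2-hydroxychromanone hemiketal, placed after the oxidation because a 5,7-dialkoxyflavan-4-ol would ionise in acid, with C3 resting in its thermodynamically preferred trans arrangement.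

Step 12
Reactants: 17 the pentabenzyl flavanone–flavone of step 11
Product: 18 (2S,3R)-5,7-dihydroxy-3-[2-hydroxy-5-(5-hydroxy-7-methoxy-4-oxo-4H-1-benzopyran-2-yl)phenyl]-2-(4-hydroxyphenyl)-2,3-dihydro-4H-1-benzopyran-4-one (CNP0361110.2)
Conditions: H2 (1 atm), 10% Pd/C, THF/MeOH, rt
Reagents that add atoms: none
Why: Catalytic hydrogenolysis of the five benzyl ethers, which should leave the methyl ether, the chelated flavanone ketone, the flavone and both stereocentres untouched at atmospheric pressure.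

Compound list
1 | 5-bromobenzene-1,3-diol | Oc1cc(O)cc(Br)c1 | starting material
2 | 1,3-bis(benzyloxy)-5-bromobenzene | Brc1cc(OCc2ccccc2)cc(OCc2ccccc2)c1 | intermediate
3 | N-{[2,4-bis(benzyloxy)-6-bromophenyl]methylidene}-N-methylmethanaminium chloride | C[N+](C)=Cc1c(Br)cc(OCc2ccccc2)cc1OCc1ccccc1.[Cl-] | intermediate (not isolated)
4 | 2,4-bis(benzyloxy)-6-bromobenzaldehyde | O=Cc1c(Br)cc(OCc2ccccc2)cc1OCc1ccccc1 | intermediate
5 | methyl 3-bromo-4-hydroxybenzoate | COC(=O)c1ccc(O)c(Br)c1 | starting material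
6 | methyl 4-(benzyloxy)-3-bromobenzoate | COC(=O)c1ccc(OCc2ccccc2)c(Br)c1 | intermediate
7 | 1-[4-(benzyloxy)phenyl]ethan-1-one | CC(=O)c1ccc(OCc2ccccc2)cc1 | starting material
8 | methyl 4-(benzyloxy)-3-{2-[4-(benzyloxy)phenyl]-2-oxoethyl}benzoate | COC(=O)c1ccc(OCc2ccccc2)c(CC(=O)c2ccc(OCc3ccccc3)cc2)c1 | intermediate
9 | methyl 4-(benzyloxy)-3-[(Z)-2-[4-(benzyloxy)phenyl]-2-({bis[(1R,2S,3R,5R)-2,6,6-trimethylbicyclo[3.1.1]heptan-3-yl]boranyl}oxy)ethenyl]benzoate | COC(=O)c1ccc(OCc2ccccc2)c(/C=C(\OB([C@@H]2C[C@@H]3C[C@H]([C@H]2C)C3(C)C)[C@@H]2C[C@@H]3C[C@H]([C@H]2C)C3(C)C)c2ccc(OCc3ccccc3)cc2)c1 | intermediate (not isolated)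
10 | methyl 4-(benzyloxy)-3-{(1S,2S)-1-[2,4-bis(benzyloxy)-6-bromophenyl]-3-[4-(benzyloxy)phenyl]-1-hydroxy-3-oxopropan-2-yl}benzoate | COC(=O)c1ccc(OCc2ccccc2)c([C@H](C(=O)c2ccc(OCc3ccccc3)cc2)[C@H](O)c2c(Br)cc(OCc3ccccc3)cc2OCc2ccccc2)c1 | intermediate
11 | methyl 4-(benzyloxy)-3-{(1S,2R,3S)-1-[2,4-bis(benzyloxy)-6-bromophenyl]-3-[4-(benzyloxy)phenyl]-1,3-dihydroxypropan-2-yl}benzoate | COC(=O)c1ccc(OCc2ccccc2)c([C@H]([C@H](O)c2ccc(OCc3ccccc3)cc2)[C@H](O)c2c(Br)cc(OCc3ccccc3)cc2OCc2ccccc2)c1 | intermediate (precursor of the key step)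
12 | methyl 4-(benzyloxy)-3-{(2S,3S,4S)-5,7-bis(benzyloxy)-2-[4-(benzyloxy)phenyl]-4-hydroxy-3,4-dihydro-2H-1-benzopyran-3-yl}benzoate | COC(=O)c1ccc(OCc2ccccc2)c([C@H]2[C@H](O)c3c(OCc4ccccc4)cc(OCc4ccccc4)cc3O[C@@H]2c2ccc(OCc3ccccc3)cc2)c1 | intermediate (product of the key step)
13 | 1-(2,6-dihydroxy-4-methoxyphenyl)ethan-1-one | CC(=O)c1c(O)cc(OC)cc1O | starting material
14 | 1-[2-(benzyloxy)-6-hydroxy-4-methoxyphenyl]ethan-1-one | CC(=O)c1c(O)cc(OC)cc1OCc1ccccc1 | intermediate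
15 | 1-[2-(benzyloxy)-6-hydroxy-4-methoxyphenyl]-3-(4-(benzyloxy)-3-{(2S,3S,4S)-5,7-bis(benzyloxy)-2-[4-(benzyloxy)phenyl]-4-hydroxy-3,4-dihydro-2H-1-benzopyran-3-yl}phenyl)propane-1,3-dione | O=C(CC(=O)c1c(O)cc(OC)cc1OCc1ccccc1)c1ccc(OCc2ccccc2)c([C@H]2[C@H](O)c3c(OCc4ccccc4)cc(OCc4ccccc4)cc3O[C@@H]2c2ccc(OCc3ccccc3)cc2)c1 | intermediate
16 | 1-[2-(benzyloxy)-6-hydroxy-4-methoxyphenyl]-3-(4-(benzyloxy)-3-{(2S,3R)-5,7-bis(benzyloxy)-2-[4-(benzyloxy)phenyl]-4-oxo-3,4-dihydro-2H-1-benzopyran-3-yl}phenyl)propane-1,3-dione | O=C(CC(=O)c1c(O)cc(OC)cc1OCc1ccccc1)c1ccc(OCc2ccccc2)c([C@H]2C(=O)c3c(OCc4ccccc4)cc(OCc4ccccc4)cc3O[C@@H]2c2ccc(OCc3ccccc3)cc2)c1 | intermediate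
17 | (2S,3R)-5,7-bis(benzyloxy)-2-[4-(benzyloxy)phenyl]-3-{2-(benzyloxy)-5-[5-(benzyloxy)-7-methoxy-4-oxo-4H-1-benzopyran-2-yl]phenyl}-2,3-dihydro-4H-1-benzopyran-4-one | COc1cc(OCc2ccccc2)c2c(=O)cc(-c3ccc(OCc4ccccc4)c([C@H]4C(=O)c5c(OCc6ccccc6)cc(OCc6ccccc6)cc5O[C@@H]4c4ccc(OCc5ccccc5)cc4)c3)oc2c1 | intermediate
18 | (2S,3R)-5,7-dihydroxy-3-[2-hydroxy-5-(5-hydroxy-7-methoxy-4-oxo-4H-1-benzopyran-2-yl)phenyl]-2-(4-hydroxyphenyl)-2,3-dihydro-4H-1-benzopyran-4-one | COc1cc(O)c2c(=O)cc(-c3ccc(O)c([C@H]4C(=O)c5c(O)cc(O)cc5O[C@@H]4c4ccc(O)cc4)c3)oc2c1 | target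

Total step count: 12. Longest linear sequence: 9 steps (steps 3, 4, 5, 6, 7, 9, 10, 11 and 12, from 5 to 18).

Steps most likely to fail

1. Step 5. The bulky diisopinocampheylboron enolate may add slowly to the 2,6-disubstituted, electron-rich aldehyde, its ligands may discriminate the aldehyde faces poorly for a benzyl ketone, and the aldol may revert or dehydrate during work-up. The fallback sets out from 6, returns at 10 and puts the absolute control on a chiral auxiliary. Palladium-catalysed coupling of 6 with the Reformatsky reagent of tert-butyl bromoacetate would give methyl 4-(benzyloxy)-3-(2-tert-butoxy-2-oxoethyl)benzoate F1. Trifluoroacetic acid would free [2-(benzyloxy)-5-(methoxycarbonyl)phenyl]acetic acid F2. Its mixed pivalic anhydride would acylate (S)-4-benzyl-2-oxazolidinone to methyl 4-(benzyloxy)-3-{2-[(4S)-4-benzyl-2-oxo-1,3-oxazolidin-3-yl]-2-oxoethyl}benzoate F3. An Evans syn aldol (Bu2BOTf, Et3N) with 4 should give methyl 4-(benzyloxy)-3-{(1S,2S)-3-[(4S)-4-benzyl-2-oxo-1,3-oxazolidin-3-yl]-1-[2,4-bis(benzyloxy)-6-bromophenyl]-1-hydroxy-3-oxopropan-2-yl}benzoate F4. Lithium ethanethiolate would displace the auxiliary to give methyl 4-(benzyloxy)-3-{(1S,2S)-1-[2,4-bis(benzyloxy)-6-bromophenyl]-3-(ethylsulfanyl)-1-hydroxy-3-oxopropan-2-yl}benzoate F5. Acylation of lithium bis[4-(benzyloxy)phenyl]cuprate at −78 °C, which should leave the methyl ester and the aryl bromide alone, would then give 10.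

2. Step 7. Oxidative addition into the ortho-substituted, electron-rich bromide may be slow, which would let hydrodebromination compete. The 1,3-diol may also sequester copper, or the hot carbonate may start intermolecular transesterification at the benzoate. The fallback sets out from 10, returns at 12 and forms the other ether bond of the ring, O1–C2, with inversion. Narasaka–Prasad reduction (Et2BOMe, NaBH4) of 10 would give the 1,3-syn diol methyl 4-(benzyloxy)-3-{(1S,2R,3R)-1-[2,4-bis(benzyloxy)-6-bromophenyl]-3-[4-(benzyloxy)phenyl]-1,3-dihydroxypropan-2-yl}benzoate F6. Miyaura borylation (B2pin2, PdCl2(dppf), KOAc) would give methyl 4-(benzyloxy)-3-{(1S,2R,3R)-1-[2,4-bis(benzyloxy)-6-(4,4,5,5-tetramethyl-1,3,2-dioxaborolan-2-yl)phenyl]-3-[4-(benzyloxy)phenyl]-1,3-dihydroxypropan-2-yl}benzoate F7. Oxidation with sodium perborate would give the phenol methyl 4-(benzyloxy)-3-{(1S,2R,3R)-1-[2,4-bis(benzyloxy)-6-hydroxyphenyl]-3-[4-(benzyloxy)phenyl]-1,3-dihydroxypropan-2-yl}benzoate F8. A Mitsunobu cyclisation (PPh3, DIAD, 0 °C) should then activate the less hindered C2 hydroxyl and close the ring with inversion at C2 to give 12.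

3. Step 10. The hypervalent iodine reagent may attack the 1,3-diketone methylene or the free phenol of the open tautomer, and the acetic acid it releases may ionise the flavan-4-ol before it is oxidised. The fallback sets out from 12, returns at 17 and changes the order so that C4 is oxidised only when no diketone is left. Silylation of 12 (TBSOTf, 2,6-lutidine) would give methyl 4-(benzyloxy)-3-{(2S,3R,4S)-5,7-bis(benzyloxy)-2-[4-(benzyloxy)phenyl]-4-[(tert-butyldimethylsilyl)oxy]-3,4-dihydro-2H-1-benzopyran-3-yl}benzoate F9. Claisen condensation with 14 as in step 9 would give 1-[2-(benzyloxy)-6-hydroxy-4-methoxyphenyl]-3-(4-(benzyloxy)-3-{(2S,3R,4S)-5,7-bis(benzyloxy)-2-[4-(benzyloxy)phenyl]-4-[(tert-butyldimethylsilyl)oxy]-3,4-dihydro-2H-1-benzopyran-3-yl}phenyl)propane-1,3-dione F10. Cyclodehydration with pyridinium p-toluenesulfonate, mild enough that the silyl ether should not ionise, would give 5-(benzyloxy)-2-(4-(benzyloxy)-3-{(2S,3R,4S)-5,7-bis(benzyloxy)-2-[4-(benzyloxy)phenyl]-4-[(tert-butyldimethylsilyl)oxy]-3,4-dihydro-2H-1-benzopyran-3-yl}phenyl)-7-methoxy-4H-1-benzopyran-4-one F11. Tetrabutylammonium fluoride would free 5-(benzyloxy)-2-(4-(benzyloxy)-3-{(2S,3S,4S)-5,7-bis(benzyloxy)-2-[4-(benzyloxy)phenyl]-4-hydroxy-3,4-dihydro-2H-1-benzopyran-3-yl}phenyl)-7-methoxy-4H-1-benzopyran-4-one F12. Dess–Martin oxidation of this alcohol would give 17.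

Further compounds
F1 | step 5 | methyl 4-(benzyloxy)-3-(2-tert-butoxy-2-oxoethyl)benzoate | COC(=O)c1ccc(OCc2ccccc2)c(CC(=O)OC(C)(C)C)c1
F2 | step 5 | [2-(benzyloxy)-5-(methoxycarbonyl)phenyl]acetic acid | COC(=O)c1ccc(OCc2ccccc2)c(CC(=O)O)c1
F3 | step 5 | methyl 4-(benzyloxy)-3-{2-[(4S)-4-benzyl-2-oxo-1,3-oxazolidin-3-yl]-2-oxoethyl}benzoate | COC(=O)c1ccc(OCc2ccccc2)c(CC(=O)N2[C@@H](Cc3ccccc3)COC2=O)c1
F4 | step 5 | methyl 4-(benzyloxy)-3-{(1S,2S)-3-[(4S)-4-benzyl-2-oxo-1,3-oxazolidin-3-yl]-1-[2,4-bis(benzyloxy)-6-bromophenyl]-1-hydroxy-3-oxopropan-2-yl}benzoate | COC(=O)c1ccc(OCc2ccccc2)c([C@H](C(=O)N2[C@@H](Cc3ccccc3)COC2=O)[C@H](O)c2c(Br)cc(OCc3ccccc3)cc2OCc2ccccc2)c1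
F5 | step 5 | methyl 4-(benzyloxy)-3-{(1S,2S)-1-[2,4-bis(benzyloxy)-6-bromophenyl]-3-(ethylsulfanyl)-1-hydroxy-3-oxopropan-2-yl}benzoate | COC(=O)c1ccc(OCc2ccccc2)c([C@H](C(=O)SCC)[C@H](O)c2c(Br)cc(OCc3ccccc3)cc2OCc2ccccc2)c1
F6 | step 7 | methyl 4-(benzyloxy)-3-{(1S,2R,3R)-1-[2,4-bis(benzyloxy)-6-bromophenyl]-3-[4-(benzyloxy)phenyl]-1,3-dihydroxypropan-2-yl}benzoate | COC(=O)c1ccc(OCc2ccccc2)c([C@H]([C@@H](O)c2ccc(OCc3ccccc3)cc2)[C@H](O)c2c(Br)cc(OCc3ccccc3)cc2OCc2ccccc2)c1
F7 | step 7 | methyl 4-(benzyloxy)-3-{(1S,2R,3R)-1-[2,4-bis(benzyloxy)-6-(4,4,5,5-tetramethyl-1,3,2-dioxaborolan-2-yl)phenyl]-3-[4-(benzyloxy)phenyl]-1,3-dihydroxypropan-2-yl}benzoate | COC(=O)c1ccc(OCc2ccccc2)c([C@H]([C@@H](O)c2ccc(OCc3ccccc3)cc2)[C@H](O)c2c(B3OC(C)(C)C(C)(C)O3)cc(OCc3ccccc3)cc2OCc2ccccc2)c1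
F8 | step 7 | methyl 4-(benzyloxy)-3-{(1S,2R,3R)-1-[2,4-bis(benzyloxy)-6-hydroxyphenyl]-3-[4-(benzyloxy)phenyl]-1,3-dihydroxypropan-2-yl}benzoate | COC(=O)c1ccc(OCc2ccccc2)c([C@H]([C@@H](O)c2ccc(OCc3ccccc3)cc2)[C@H](O)c2c(O)cc(OCc3ccccc3)cc2OCc2ccccc2)c1
F9 | step 10 | methyl 4-(benzyloxy)-3-{(2S,3R,4S)-5,7-bis(benzyloxy)-2-[4-(benzyloxy)phenyl]-4-[(tert-butyldimethylsilyl)oxy]-3,4-dihydro-2H-1-benzopyran-3-yl}benzoate | COC(=O)c1ccc(OCc2ccccc2)c([C@H]2[C@H](O[Si](C)(C)C(C)(C)C)c3c(OCc4ccccc4)cc(OCc4ccccc4)cc3O[C@@H]2c2ccc(OCc3ccccc3)cc2)c1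
F10 | step 10 | 1-[2-(benzyloxy)-6-hydroxy-4-methoxyphenyl]-3-(4-(benzyloxy)-3-{(2S,3R,4S)-5,7-bis(benzyloxy)-2-[4-(benzyloxy)phenyl]-4-[(tert-butyldimethylsilyl)oxy]-3,4-dihydro-2H-1-benzopyran-3-yl}phenyl)propane-1,3-dione | O=C(CC(=O)c1c(O)cc(OC)cc1OCc1ccccc1)c1ccc(OCc2ccccc2)c([C@H]2[C@H](O[Si](C)(C)C(C)(C)C)c3c(OCc4ccccc4)cc(OCc4ccccc4)cc3O[C@@H]2c2ccc(OCc3ccccc3)cc2)c1
F11 | step 10 | 5-(benzyloxy)-2-(4-(benzyloxy)-3-{(2S,3R,4S)-5,7-bis(benzyloxy)-2-[4-(benzyloxy)phenyl]-4-[(tert-butyldimethylsilyl)oxy]-3,4-dihydro-2H-1-benzopyran-3-yl}phenyl)-7-methoxy-4H-1-benzopyran-4-one | COc1cc(OCc2ccccc2)c2c(=O)cc(-c3ccc(OCc4ccccc4)c([C@H]4[C@H](O[Si](C)(C)C(C)(C)C)c5c(OCc6ccccc6)cc(OCc6ccccc6)cc5O[C@@H]4c4ccc(OCc5ccccc5)cc4)c3)oc2c1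
F12 | step 10 | 5-(benzyloxy)-2-(4-(benzyloxy)-3-{(2S,3S,4S)-5,7-bis(benzyloxy)-2-[4-(benzyloxy)phenyl]-4-hydroxy-3,4-dihydro-2H-1-benzopyran-3-yl}phenyl)-7-methoxy-4H-1-benzopyran-4-one | COc1cc(OCc2ccccc2)c2c(=O)cc(-c3ccc(OCc4ccccc4)c([C@H]4[C@H](O)c5c(OCc6ccccc6)cc(OCc6ccccc6)cc5O[C@@H]4c4ccc(OCc5ccccc5)cc4)c3)oc2c1
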